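**Plan**

- Retrosynthesis: the C12 silyl ether and C7 acetate are removed, then C7–C8 is cut (aldol) to give enal 23 and chloro-enone 20. The two ring bonds C8–C9 and C11–C12 are then cut together.
- Enabling feature: the ring is a 4-hydroxycyclopent-2-enone. C12 (carbinol) with C8 is a masked ketone carbonyl plus its α-carbon. C9–C10–C11 is an enoyl unit whose β-carbon becomes nucleophilic once C9, as an acylsilane, has accepted the enolate and undergone a Brook rearrangement.
- Forward order: acylsilane 5 (steps 1–3) and regiodefined enol ether 11 (steps 4–5) are joined to the five-membered ring in step 6. The silyl enol ether so formed places Cl at C10, and sulfoxide elimination unveils the enone (step 7).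
- Stereochemistry: C12 is formed racemic in step 6. It is selected in step 8, where a reagent-controlled CBS reduction turns the enantiomers into separable diastereomers, and step 9 reoxidises. C8 and C7 come from the aldol (attack anti to the oct-2-enyl chain; anti aldol from the ring-locked E-enolate).
- Both Z-olefins come from syn processes (carbocupration of acetylene, Lindlar reduction). Acetylation and desilylation finish the route.

Key step: step 6

Remark: methyl 7-hydroxyhept-5-ynoate (21) is taken as a purchasable prostaglandin side-chain building block; prostanoid numbering is used in the text (ring C8–C12: C9 carbonyl, C10 chloro carbon, C11 vinylic CH, C12 carbinol carbon; C7 acetoxy carbon).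

**Step 1**
Reactants: 1 ethyl vinyl ether
Product: 3 1-[tert-butyl(dimethyl)silyl]ethan-1-one, via silyl vinyl ether 2 (not isolated)
Conditions: t-BuLi, THF, −78 → 0 °C; t-BuMe2SiCl, −78 °C → rt; then 1 M HCl, acetone, rt
Reagents that add atoms: tert-butyldimethylsilyl chloride, CC(C)(C)[Si](C)(C)Cl; water, O
Why: α-Lithiation of the vinyl ether, C-silylation and hydrolysis of the 1-silyl enol ether is the standard masked-acyl-anion route to acylsilanes.

**Step 2**
Reactants: 3 1-[tert-butyl(dimethyl)silyl]ethan-1-one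
Product: 4 (2Z)-1-[tert-butyl(dimethyl)silyl]-3-hydroxyprop-2-en-1-one
Conditions: LiN(iPr)2, THF, −78 °C; HCO2CH2CF3, −78 °C; aqueous HCl work-up
Reagents that add atoms: 2,2,2-trifluoroethyl formate, O=COCC(F)(F)F
Why: Claisen formylation of the kinetic lithium enolate of the acylsilane with an activated formate at −78 °C should give the hydroxymethylene ketone while avoiding alkoxide attack at silicon.

**Step 3**
Reactants: 4 (2Z)-1-[tert-butyl(dimethyl)silyl]-3-hydroxyprop-2-en-1-one
Product: 5 (2E)-1-[tert-butyl(dimethyl)silyl]-3-(phenylsulfanyl)prop-2-en-1-one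
Conditions: PhSH, TsOH·H2O (cat.), benzene, reflux, Dean–Stark trap, in the dark
Reagents that add atoms: thiophenol, Sc1ccccc1
Why: Acid-catalysed condensation of the thiol with the hydroxymethylene ketone (addition–dehydration at the aldehyde carbon) should give the vinylogous thioester as the thermodynamically preferred E isomer.

**Step 4**
Reactants: 6 1,3-dibromopropan-2-one
Product: 7 [(3-bromoprop-1-en-2-yl)oxy]trimethylsilane
Conditions: Zn–Cu couple, Me3SiCl, MeCN–Et2O, 0 °C
Reagents that add atoms: chlorotrimethylsilane, C[Si](C)(C)Cl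
Why: Reductive silylation, in which zinc inserts into one C–Br bond of the symmetrical dibromo ketone and the zinc enolate is O-silylated, is the established entry to 2-siloxyallyl bromides and fixes the enol double bond on the debrominated carbon.

**Step 5**
Reactants: 8 pentylmagnesium bromide; 9 acetylene; 7 [(3-bromoprop-1-en-2-yl)oxy]trimethylsilane
Product: 11 trimethyl{[(4Z)-deca-1,4-dien-2-yl]oxy}silane, via alkenylcopper reagent 10 (not isolated)
Conditions: CuBr·SMe2, Et2O–Me2S, −45 °C; HC≡CH, −25 °C; then 7, THF, −30 → 0 °C; non-aqueous work-up, distillation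
Reagents that add atoms: none
Why: syn-Carbocupration of acetylene gives the Z-alkenylcopper 10, which should substitute the allylic bromide with retention of olefin geometry (SN2 and SN2' give the same product because the siloxyallyl unit is symmetric), so the Z-olefin of the ω-chain and an enol ether fixed toward the future ring CH2 are obtained together.

**Step 6**
Reactants: 11 trimethyl{[(4Z)-deca-1,4-dien-2-yl]oxy}silane; 5 (2E)-1-[tert-butyl(dimethyl)silyl]-3-(phenylsulfanyl)prop-2-en-1-one
Product: 15 rac-tert-butyl(dimethyl){[4-[(2Z)-oct-2-en-1-yl]-3-(phenylsulfanyl)-4-(triethylsilyloxy)cyclopent-1-en-1-yl]oxy}silane, via lithium enolate 12 (not isolated), via adduct alkoxide 13 (not isolated), via cyclised alkoxide 14 (not isolated)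
Conditions: MeLi, THF, 0 °C; then 5, −80 → −30 °C; then Et3SiOTf, −78 → 0 °C
Reagents that add atoms: triethylsilyl trifluoromethanesulfonate, CC[Si](CC)(CC)OS(=O)(=O)C(F)(F)F
Why: The lithium enolate 12 adds through carbon to the acylsilane carbonyl of 5 (first C–C bond, C8–C9), and the α-silyl alkoxide 13 undergoes a [1,2]-Brook rearrangement (C→O silyl shift) that turns C9 into the head of a siloxy-allyl anion whose charge is delocalised to, and stabilised at, the sulfur-bearing C11. C11 then attacks the ketone carbonyl C12 that the enolate brought along (second C–C bond), closing the cyclopentene by a 5-exo-trig addition, directly or through a vinylcyclopropanolate that ring-expands, to give alkoxide 14, which is capped in the flask by Et3SiOTf. The closest known reaction type is the Brook rearrangement-mediated [3+2] annulation of β-(phenylthio)- or β-silyl-acryloylsilanes with lithium enolates of alkyl methyl ketones, which gives 4-hydroxy-3-(phenylthio)cyclopent-1-enyl silyl ethers. The quaternary carbinol carbon C12 is formed as a racemate and its configuration is selected in step 8, while the configuration at C11 is immaterial because that carbon becomes sp2 in step 7. The step needs 1,2- over 1,4-addition to 5, ring closure in preference to proton transfer from the allylic α-CH2, and a single enolate regioisomer: the acylsilane carbonyl is the most electrophilic site and the β-thio group deactivates the conjugate position, the temperature is kept at −80 to −30 °C, the ketone has no α,β-unsaturation so the [3+4] pathway of enone enolates is closed, and 12 is made regiospecifically from 11 and not by deprotonation.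

**Step 7**
Reactants: 15 rac-tert-butyl(dimethyl){[4-[(2Z)-oct-2-en-1-yl]-3-(phenylsulfanyl)-4-(triethylsilyloxy)cyclopent-1-en-1-yl]oxy}silane
Product: 18 rac-2-chloro-4-[(2Z)-oct-2-en-1-yl]-4-(triethylsilyloxy)cyclopent-2-en-1-one, via sulfoxide 16 (not isolated), via chloro sulfinyl ketone 17 (not isolated)
Conditions: mCPBA (1.0 equiv), NaHCO3, CH2Cl2, −78 °C; NCS, −78 → 0 °C; then CaCO3, 35 °C
Reagents that add atoms: N-chlorosuccinimide, O=C1CCC(=O)N1Cl
Why: Chemoselective sulfide-to-sulfoxide oxidation (the peracid reacts far faster at sulfur than at the enol ether or the Z-olefin at −78 °C) is followed by electrophilic α-chlorination of the regiodefined silyl enol ether at C10 and thermal syn-elimination of benzenesulfenic acid from the β-keto sulfoxide (C10–H is the only β-hydrogen, C12 being quaternary), which should give the 2-chloro-enone with chlorine and double bond placed by the annulation.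

**Step 8**
Reactants: 18 rac-2-chloro-4-[(2Z)-oct-2-en-1-yl]-4-(triethylsilyloxy)cyclopent-2-en-1-one
Product: 19 (1R,4S)-2-chloro-4-[(2Z)-oct-2-en-1-yl]-4-(triethylsilyloxy)cyclopent-2-en-1-ol
Conditions: (S)-2-methyl-CBS-oxazaborolidine [(S)-1-methyl-3,3-diphenyltetrahydro-1H,3H-pyrrolo[1,2-c][1,3,2]oxazaborole], catecholborane, toluene, −78 °C; chromatographic separation of the two diastereomers
Reagents that add atoms: none
Why: Corey–Bakshi–Shibata reduction under reagent control (chlorovinyl carbon as the large and ring CH2 as the small carbonyl substituent, C12 being remote) should give the 1R carbinol from both enantiomers of 18, so the racemate becomes the cis-(1R,4S) and trans-(1R,4R) diastereomers, and isolation of the cis isomer 19 selects the C12 configuration of the target.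

**Step 9**
Reactants: 19 (1R,4S)-2-chloro-4-[(2Z)-oct-2-en-1-yl]-4-(triethylsilyloxy)cyclopent-2-en-1-ol
Product: 20 (4S)-2-chloro-4-[(2Z)-oct-2-en-1-yl]-4-(triethylsilyloxy)cyclopent-2-en-1-one
Conditions: Dess–Martin periodinane (1,1,1-triacetoxy-1,1-dihydro-1,2-benziodoxol-3(1H)-one), NaHCO3, CH2Cl2, 0 °C → rt
Reagents that add atoms: none
Why: Dess–Martin oxidation of the allylic alcohol returns the enone without touching C12, so the (4S)-enone should be obtained as a single enantiomer.

**Step 10**
Reactants: 21 methyl 7-hydroxyhept-5-ynoate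
Product: 22 methyl (5Z)-7-hydroxyhept-5-enoate
Conditions: H2 (1 atm), Pd/CaCO3 poisoned with Pb(OAc)2 (Lindlar catalyst), quinoline, EtOAc, rt
Reagents that add atoms: none
Why: Lindlar semi-hydrogenation adds H2 syn on the poisoned palladium surface and should stop at the Z-olefin.

**Step 11**
Reactants: 22 methyl (5Z)-7-hydroxyhept-5-enoate
Product: 23 methyl (5Z)-7-oxohept-5-enoate
Conditions: Dess–Martin periodinane, NaHCO3, CH2Cl2, 0 °C; used at once
Reagents that add atoms: none
Why: Buffered Dess–Martin oxidation of the Z-allylic alcohol should give the Z-enal without acid- or base-induced isomerisation, provided it is used directly.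

**Step 12**
Reactants: 20 (4S)-2-chloro-4-[(2Z)-oct-2-en-1-yl]-4-(triethylsilyloxy)cyclopent-2-en-1-one; 23 methyl (5Z)-7-oxohept-5-enoate
Product: 25 methyl (5Z,7S)-7-[(1R,2S)-4-chloro-2-[(2Z)-oct-2-en-1-yl]-5-oxo-2-(triethylsilyloxy)cyclopent-3-en-1-yl]-7-hydroxyhept-5-enoate, via lithium dienolate 24 (not isolated)
Conditions: LiN(iPr)2, THF, −78 °C; then 23, −78 °C, short reaction time; aqueous NH4Cl at −78 °C
Reagents that add atoms: none
Why: Kinetic deprotonation can occur only at C8 (the other α-carbon is vinylic), and the ring-locked E-enolate 24 should add to the aldehyde on the face anti to the oct-2-enyl chain (syn to the smaller silyloxy oxygen) to set C8 (R) and through a closed Zimmerman–Traxler transition state to give the anti aldol that sets C7 (S), while the low temperature and cold quench guard against retro-aldol, β-elimination and Z-to-E isomerisation.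

**Step 13**
Reactants: 25 methyl (5Z,7S)-7-[(1R,2S)-4-chloro-2-[(2Z)-oct-2-en-1-yl]-5-oxo-2-(triethylsilyloxy)cyclopent-3-en-1-yl]-7-hydroxyhept-5-enoate
Product: 26 methyl (5Z,7S)-7-acetoxy-7-[(1R,2S)-4-chloro-2-[(2Z)-oct-2-en-1-yl]-5-oxo-2-(triethylsilyloxy)cyclopent-3-en-1-yl]hept-5-enoate
Conditions: Ac2O, pyridine, DMAP (cat.), CH2Cl2, 0 °C
Reagents that add atoms: acetic anhydride, CC(=O)OC(C)=O
Why: DMAP-catalysed acetylation of the secondary allylic alcohol at 0 °C proceeds with retention at C7 and should be fast enough to outrun E1cB loss of the β-oxygen substituent.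

**Step 14**
Reactants: 26 methyl (5Z,7S)-7-acetoxy-7-[(1R,2S)-4-chloro-2-[(2Z)-oct-2-en-1-yl]-5-oxo-2-(triethylsilyloxy)cyclopent-3-en-1-yl]hept-5-enoate
Product: 27 punaglandin 8
Conditions: HF·pyridine, pyridine, THF, 0 °C
Reagents that add atoms: none
Why: Fluoride cleavage of the tertiary triethylsilyl ether under buffered, weakly acidic conditions avoids base-induced elimination of the C7 acetate and should give punaglandin 8 with all three stereocentres unchanged.

**Compound list**

1 | ethyl vinyl ether | C=COCC | starting material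
2 | tert-butyl(1-ethoxyethenyl)dimethylsilane | C=C(OCC)[Si](C)(C)C(C)(C)C | intermediate
3 | 1-[tert-butyl(dimethyl)silyl]ethan-1-one | CC(=O)[Si](C)(C)C(C)(C)C | intermediate
4 | (2Z)-1-[tert-butyl(dimethyl)silyl]-3-hydroxyprop-2-en-1-one (enol form of the formyl acylsilane) | O=C(/C=C\O)[Si](C)(C)C(C)(C)C | intermediate
5 | (2E)-1-[tert-butyl(dimethyl)silyl]-3-(phenylsulfanyl)prop-2-en-1-one | O=C(/C=C/Sc1ccccc1)[Si](C)(C)C(C)(C)C | intermediate
6 | 1,3-dibromopropan-2-one | O=C(CBr)CBr | starting material
7 | [(3-bromoprop-1-en-2-yl)oxy]trimethylsilane | C=C(CBr)O[Si](C)(C)C | intermediate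
8 | pentylmagnesium bromide | CCCCC[Mg]Br | starting material
9 | acetylene | C#C | starting material
10 | (1Z)-hept-1-en-1-ylcopper (magnesium bromide complex) | CCCCC/C=C\[Cu] | intermediate
11 | trimethyl{[(4Z)-deca-1,4-dien-2-yl]oxy}silane | C=C(O[Si](C)(C)C)C/C=C\CCCCC | intermediate
12 | lithium (4Z)-deca-1,4-dien-2-olate | [Li]OC(=C)C/C=C\CCCCC | intermediate
13 | lithium (1E,7Z)-3-[tert-butyl(dimethyl)silyl]-5-oxo-1-(phenylsulfanyl)trideca-1,7-dien-3-olate | CCCCC/C=C\CC(=O)CC(O[Li])(/C=C/Sc1ccccc1)[Si](C)(C)C(C)(C)C | intermediate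
14 | lithium 4-{[tert-butyl(dimethyl)silyl]oxy}-1-[(2Z)-oct-2-en-1-yl]-2-(phenylsulfanyl)cyclopent-3-en-1-olate (racemic) | CCCCC/C=C\CC1(O[Li])CC(O[Si](C)(C)C(C)(C)C)=CC1Sc1ccccc1 | intermediate
15 | rac-tert-butyl(dimethyl){[4-[(2Z)-oct-2-en-1-yl]-3-(phenylsulfanyl)-4-(triethylsilyloxy)cyclopent-1-en-1-yl]oxy}silane (either C3 epimer serves) | CCCCC/C=C\CC1(O[Si](CC)(CC)CC)CC(O[Si](C)(C)C(C)(C)C)=CC1Sc1ccccc1 | intermediate
16 | rac-{[3-(benzenesulfinyl)-4-[(2Z)-oct-2-en-1-yl]-4-(triethylsilyloxy)cyclopent-1-en-1-yl]oxy}(tert-butyl)dimethylsilane | CCCCC/C=C\CC1(O[Si](CC)(CC)CC)CC(O[Si](C)(C)C(C)(C)C)=CC1S(=O)c1ccccc1 | intermediate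
17 | rac-3-(benzenesulfinyl)-2-chloro-4-[(2Z)-oct-2-en-1-yl]-4-(triethylsilyloxy)cyclopentan-1-one | CCCCC/C=C\CC1(O[Si](CC)(CC)CC)CC(=O)C(Cl)C1S(=O)c1ccccc1 | intermediate
18 | rac-2-chloro-4-[(2Z)-oct-2-en-1-yl]-4-(triethylsilyloxy)cyclopent-2-en-1-one | CCCCC/C=C\CC1(O[Si](CC)(CC)CC)C=C(Cl)C(=O)C1 | intermediate
19 | (1R,4S)-2-chloro-4-[(2Z)-oct-2-en-1-yl]-4-(triethylsilyloxy)cyclopent-2-en-1-ol (cis) | CCCCC/C=C\C[C@@]1(O[Si](CC)(CC)CC)C=C(Cl)[C@H](O)C1 | intermediate
20 | (4S)-2-chloro-4-[(2Z)-oct-2-en-1-yl]-4-(triethylsilyloxy)cyclopent-2-en-1-one | CCCCC/C=C\C[C@@]1(O[Si](CC)(CC)CC)C=C(Cl)C(=O)C1 | intermediate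
21 | methyl 7-hydroxyhept-5-ynoate | COC(=O)CCCC#CCO | starting material
22 | methyl (5Z)-7-hydroxyhept-5-enoate | COC(=O)CCC/C=C\CO | intermediate
23 | methyl (5Z)-7-oxohept-5-enoate | COC(=O)CCC/C=C\C=O | intermediate
24 | lithium (3S)-5-chloro-3-[(2Z)-oct-2-en-1-yl]-3-(triethylsilyloxy)cyclopenta-1,4-dien-1-olate | CCCCC/C=C\C[C@@]1(O[Si](CC)(CC)CC)C=C(Cl)C(O[Li])=C1 | intermediate
25 | methyl (5Z,7S)-7-[(1R,2S)-4-chloro-2-[(2Z)-oct-2-en-1-yl]-5-oxo-2-(triethylsilyloxy)cyclopent-3-en-1-yl]-7-hydroxyhept-5-enoate | CCCCC/C=C\C[C@@]1(O[Si](CC)(CC)CC)C=C(Cl)C(=O)[C@@H]1[C@H](/C=C\CCCC(=O)OC)O | intermediate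
26 | methyl (5Z,7S)-7-acetoxy-7-[(1R,2S)-4-chloro-2-[(2Z)-oct-2-en-1-yl]-5-oxo-2-(triethylsilyloxy)cyclopent-3-en-1-yl]hept-5-enoate | CCCCC/C=C\C[C@@]1(O[Si](CC)(CC)CC)C=C(Cl)C(=O)[C@@H]1[C@H](/C=C\CCCC(=O)OC)OC(C)=O | intermediate
27 | punaglandin 8, methyl (5Z,7S)-7-acetoxy-7-[(1R,2S)-4-chloro-2-hydroxy-2-[(2Z)-oct-2-en-1-yl]-5-oxocyclopent-3-en-1-yl]hept-5-enoate | CCCCC/C=C\C[C@@]1(O)C=C(Cl)C(=O)[C@@H]1[C@H](/C=C\CCCC(=O)OC)OC(C)=O | target

**Step count and risks**

Total step count: 14. Longest linear sequence: 10 steps (1, 2, 3, 6, 7, 8, 9, 12, 13, 14).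

Steps most likely to fail:

Step 6. The siloxy-allyl anion may be quenched by proton transfer from the doubly activated allylic α-CH2 of the ketone part (or the skipped diene may isomerise) before it closes the ring, or 5 may be attacked in the conjugate sense. Fallback, setting out from 5: the kinetic lithium enolate of commercial 4,4-dimethoxybutan-2-one (LiN(iPr)2, THF, −78 °C), which has no allylic α-hydrogen, is used in the same annulation with Et3SiOTf capping and should give tert-butyl{[4-(2,2-dimethoxyethyl)-3-(phenylsulfanyl)-4-(triethylsilyloxy)cyclopent-1-en-1-yl]oxy}dimethylsilane F1. The conditions of step 7 should convert it into rac-2-chloro-4-(2,2-dimethoxyethyl)-4-(triethylsilyloxy)cyclopent-2-en-1-one F2, and the reduction and separation of step 8 should give (1R,4R)-2-chloro-4-(2,2-dimethoxyethyl)-4-(triethylsilyloxy)cyclopent-2-en-1-ol F3 (same spatial arrangement as 19). Mild acetal hydrolysis (LiBF4, wet MeCN) should give 2-[(1R,4R)-3-chloro-4-hydroxy-1-(triethylsilyloxy)cyclopent-2-en-1-yl]acetaldehyde F4, and a salt-free Wittig reaction with hexylidene(triphenyl)phosphorane (hexyltriphenylphosphonium bromide, NaN(SiMe3)2, THF, −78 °C) installs the Z-olefin and comes back to the route at 19.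

Step 7. The peracid may attack the silyl enol ether, or the allylic sulfoxide may undergo a [2,3]-sigmatropic (Mislow–Evans) shift and lose sulfur before the chlorination, so that the enone forms without chlorine. Fallback, setting out from 15: selective cleavage of the enol silyl ether (Bu4NF, AcOH, THF, −20 °C) should give rac-4-[(2Z)-oct-2-en-1-yl]-3-(phenylsulfanyl)-4-(triethylsilyloxy)cyclopentan-1-one F5. Oxidation with NaIO4 (MeOH–H2O) and thermal sulfoxide elimination should give rac-4-[(2Z)-oct-2-en-1-yl]-4-(triethylsilyloxy)cyclopent-2-en-1-one F6. Nucleophilic epoxidation (H2O2, NaOH, MeOH, 0 °C), which leaves the isolated Z-olefin alone, should give rac-4-[(2Z)-oct-2-en-1-yl]-4-(triethylsilyloxy)-6-oxabicyclo[3.1.0]hexan-2-one F7. Anhydrous HCl in CH2Cl2 at −20 °C then opens the epoxide at the α-carbon and dehydrates the chlorohydrin, and the sequence comes back to the route at 18 (any desilylated material being re-silylated with Et3SiOTf).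

Step 8. Substrate bias from the quaternary centre may override reagent control for one enantiomer, or the diastereomers may not separate, so that material of low enantiomeric purity is carried on. Fallback, setting out from 18: Luche reduction (NaBH4, CeCl3·7H2O, MeOH, −78 °C) and separation of the cis isomer should give rac-cis-2-chloro-4-[(2Z)-oct-2-en-1-yl]-4-(triethylsilyloxy)cyclopent-2-en-1-ol F8. Steglich esterification with (S)-2-methoxy-2-phenylacetic acid (DCC, DMAP, CH2Cl2) gives two diastereomeric esters, from which (1R,4S)-2-chloro-4-[(2Z)-oct-2-en-1-yl]-4-(triethylsilyloxy)cyclopent-2-en-1-yl (2S)-2-methoxy-2-phenylacetate F9 is separated by chromatography or crystallisation. Methanolysis (K2CO3, MeOH, 0 °C) comes back to the route at 19.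

Further compounds
F1 | step 6 | tert-butyl{[4-(2,2-dimethoxyethyl)-3-(phenylsulfanyl)-4-(triethylsilyloxy)cyclopent-1-en-1-yl]oxy}dimethylsilane (racemic) | COC(CC1(O[Si](CC)(CC)CC)CC(O[Si](C)(C)C(C)(C)C)=CC1Sc1ccccc1)OC
F2 | step 6 | rac-2-chloro-4-(2,2-dimethoxyethyl)-4-(triethylsilyloxy)cyclopent-2-en-1-one | COC(CC1(O[Si](CC)(CC)CC)C=C(Cl)C(=O)C1)OC
F3 | step 6 | (1R,4R)-2-chloro-4-(2,2-dimethoxyethyl)-4-(triethylsilyloxy)cyclopent-2-en-1-ol | COC(C[C@@]1(O[Si](CC)(CC)CC)C=C(Cl)[C@H](O)C1)OC
F4 | step 6 | 2-[(1R,4R)-3-chloro-4-hydroxy-1-(triethylsilyloxy)cyclopent-2-en-1-yl]acetaldehyde | O=CC[C@@]1(O[Si](CC)(CC)CC)C=C(Cl)[C@H](O)C1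
F5 | step 7 | rac-4-[(2Z)-oct-2-en-1-yl]-3-(phenylsulfanyl)-4-(triethylsilyloxy)cyclopentan-1-one | CCCCC/C=C\CC1(O[Si](CC)(CC)CC)CC(=O)CC1Sc1ccccc1
F6 | step 7 | rac-4-[(2Z)-oct-2-en-1-yl]-4-(triethylsilyloxy)cyclopent-2-en-1-one | CCCCC/C=C\CC1(O[Si](CC)(CC)CC)C=CC(=O)C1
F7 | step 7 | rac-4-[(2Z)-oct-2-en-1-yl]-4-(triethylsilyloxy)-6-oxabicyclo[3.1.0]hexan-2-one | CCCCC/C=C\CC1(O[Si](CC)(CC)CC)CC(=O)C2OC12
F8 | step 8 | rac-cis-2-chloro-4-[(2Z)-oct-2-en-1-yl]-4-(triethylsilyloxy)cyclopent-2-en-1-ol | CCCCC/C=C\CC1(O[Si](CC)(CC)CC)C=C(Cl)C(O)C1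
F9 | step 8 | (1R,4S)-2-chloro-4-[(2Z)-oct-2-en-1-yl]-4-(triethylsilyloxy)cyclopent-2-en-1-yl (2S)-2-methoxy-2-phenylacetate | CCCCC/C=C\C[C@@]1(O[Si](CC)(CC)CC)C=C(Cl)[C@H](OC(=O)[C@@H](OC)c2ccccc2)C1
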